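Start from what is left: of the 0.240 M of Sbt charged to the teal flask, 0.149 M has not come out as Pdt at 29 min. The flask whose share of Pdt you are asked about is blue, where Sbt is the limiting reagent, with 0.200 M against 0.360 M of Ptn, so Sbt is the one to keep books on.

| setting | grey | teal | red | blue |
|---|---|---|---|---|
| Sbt | 0.600 M | 0.240 M | 0.600 M | 0.200 M |
| Ptn | 0.720 M | 0.360 M | 0.720 M | 0.360 M |
| Ctl | 0.00600 M | 0.00600 M | 0.0180 M | 0.00600 M |
| time |  |  |  | 29 min |

| grey run: time / min | grey run: [Pdt] / M | teal run: time / min | teal run: [Pdt] / M | red run: time / min | red run: [Pdt] / M |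
|---|---|---|---|---|---|
| 1.2 | 0.0076 | 1.2 | 0.0087 | 1.2 | 0.0116 |
| 2.0 | 0.0095 | 2.0 | 0.0057 | 2.0 | 0.0239 |
| 3.4 | 0.0149 | 3.4 | 0.0070 | 3.4 | 0.0447 |
| 5.8 | 0.0305 | 5.8 | 0.0162 | 5.8 | 0.0895 |
| 9.9 | 0.0564 | 9.9 | 0.0253 | 9.9 | 0.1640 |
| 17 | 0.1200 | 17 | 0.0488 | 17 | 0.2914 |
| 29 | 0.2434 | 29 | 0.0910 | 29 | 0.4575 |

(each reading ± 0.002 M)

* reaction order in [Ctl] at the outset, round the charge of the grey run, defined at two percent of the Sbt turned into Pdt
* the teal run starts with 0.360 M less of Sbt and of Ptn than the grey run, and with no Pdt. Compared where both hold the same amount of Sbt, once fifteen percent of what the teal run was charged with has turned into Pdt, is the teal run faster, slower or alike (within a tenth)?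
* Pdt in the blue run at 29 min, as a share of the Sbt charged

- Overall: Sbt + Ptn -> Pdt, with Ctl as catalyst.
- Constant volume, constant temperature.
- The analysis sees a species whether free or bound.
- "The second partner" is Ptn.
- An order is taken over about fifteen percent of the charge, up and down.

Count the books in turnovers, where one turnover is one Pdt made per Ctl charged. The teal charge allows 40.0 turnovers. At 29 min the Pdt entry takes 15.2 of them and the leftover holds the other 24.8, which gives the teal flask 37.9%. Call this the turnover share: turnovers made divided by turnovers the charge allows. One teal reading's scatter is worth 0.833% of that charge.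

Compare grey and teal by share, not by count. With the same Ctl, at 17 min the grey flask has 20.0 turnovers and the teal flask 8.13, yet their shares read 20.0% and 20.3%. At 29 min grey reads 40.6%, so the two part a little. The blue charge lies next to teal's, and blue has teal's Ptn and Ctl, so I take teal's share.

My books for the blue flask then run like this. The charge allows 33.3 turnovers. At 29 min the Pdt entry is 12.6 turnovers, or 0.0758 M, and the leftover is 0.124 M, which closes on the 0.200 M charged. I commit to 37.9% of the blue charge.

The forecast, made from the same runs, gives 0.95 for the order in Ctl, slower for teal against grey, and 37.5% for blue, slightly below my figure. Its ground for blue: “Blue should resemble teal's 38% conversion.”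

The simulation gives 0.88 for the order, slower for teal, with its rate 0.36 of grey's at equal Sbt, and 38.2% for blue.

    Ctl + Sbt → X + Lvg (9.420 L mol⁻¹ min⁻¹)
    X + Ptn → Pdt + Ctl (5.304 L mol⁻¹ min⁻¹)
    Sbt + Ptn + Pdt → 2 Pdt (1.032 L² mol⁻² min⁻¹)
    Sbt + Ptn ⇌ Sbt.Ptn, settled at all times (8.060 L mol⁻¹)

Blue's 38.2% is 12.7 turnovers of the 33.3 its charge allows, against 12.6 carried from teal. Grey and teal reach a quarter of their charge at 20.4 min and 19.9 min, though that is 25.0 turnovers in grey and 10.0 in teal. Blue's leftover stands mainly because Sbt and Ptn tie up as Sbt.Ptn: with that binding taken away, blue reaches 79.6% at 29 min, which is 26.5 turnovers.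

The runs come from a simulation with constants of no real substance; noise was put on by code.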